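## Structural features

Pseudopentafuhalol D is an achiral chain of five benzene rings (A to E in the order of the SMILES string) held together only by four diaryl ether oxygens; there is no stereocentre, no C–C bond between rings, and thirteen free phenolic hydroxyls. Ring positions are written here with a lower-case ring letter and the locant in SMILES order (a1 to a6, b1 to b6 and so on). Ring A is a 2,4,6-trihydroxyphenyl unit bound through a4; ring B carries its two ether oxygens on the neighbouring carbons b1 (to A) and b6 (to C) and hydroxyls on b3 and b5; ring C is bound through c1 (to B) and c5 (to D) with hydroxyls on c3 and c4; ring D is oxygenated everywhere except d2, with ether oxygens on the neighbouring d1 (to C) and d6 (to E) and hydroxyls on d3, d4 and d5; ring E is a 3,4,5-trihydroxyphenyl unit bound through e1. The fragile part is the free polyphenol: the pyrogallol- and hydroxyhydroquinone-type rings are oxidised by air, fastest in base, so every hydroxyl has to stay masked until the last step and the masks must come off under neutral conditions. The real difficulty lies in the four ether bonds, because all rings are electron-rich, every ether carbon has an oxygen-bearing neighbour, and the target contains no electron-withdrawing group that could drive an addition–elimination. On rings B and D two neighbouring oxygens must also be told apart, one for each neighbouring ring. The key step exploits that the a1 hydroxyl is para to a4, the c4 hydroxyl is para to c1 and ortho to c5, and the e4 hydroxyl is para to e1: each of these three hydroxyls can be carried as a formyl group that activates a halide on exactly the ether carbons and is afterwards exchanged for oxygen.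

## Logic of the disconnections

33 to 32: the ten O–CH2Ph bonds are cut. All oxidation-sensitive hydroxyls are thereby masked by a single group that leaves in one neutral operation. The forward step must cleave ten benzyl ethers without touching the four diaryl ethers, and 32 may contain nothing else that is reducible.

32 to 30 (key disconnection): the C–O bonds at a1, c4 and e4 are cut and each oxygen is replaced by a formyl carbon. These are the only three positions that stand para or ortho to every ether carbon of rings A, C and E, so the same carbons that become hydroxyls can first serve as activating groups. Three electron-rich rings turn into electron-poor benzaldehydes and three hydroxyls need no protecting group. The forward step must achieve aryl migration at three sites of unequal electron density in one operation and must spare ten benzyl ethers and the very electron-rich rings B and D.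

30 to 29 and 26: the c5–O bond (oxygen on d1) is cut, so that a trimer and a dimer of similar size are joined last. The forward step is a displacement of the fluoride next to the formyl group of ring C by a large phenoxide, and it must not exchange the aryloxy groups that already stand para to formyl groups.

29 to 13 and 28: the c1–O bond (oxygen on b6) is cut. Ring C is then a simple difluorobenzaldehyde that takes up its two neighbours one after the other. The forward step must select the fluoride para to formyl and leave the ortho fluoride for the next step.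

13 to 12, then to 11 and 4: first the O–allyl bond on b6, then the a4–O bond (oxygen on b1). The bromide of 4 is flanked by two benzyloxy groups and is the hardest electrophile of the route, so this ether is made first, on small molecules. The temporary group on b6 must survive base and copper and must leave without harming aldehyde or benzyl ethers; allyl meets this.

26 to 25, then to 20 and 24: first the O–allyl bond on d1, then the e1–O bond (oxygen on d6). The unhindered fluoride of 24, para to formyl, is matched with the more hindered oxygen of ring D, and the less hindered d1 oxygen is saved for the crowded ortho position of ring C.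

11 back to 5 (through 9, 8 and 7): the b1–O bond is traced to a formyl carbon, the allyl group is removed, the b1–CHO bond is cut, and the b6–O bond is traced to the formyl carbon of 5. The two neighbouring oxygens of ring B thus enter one after the other and are never equivalent. The order of events (free the first oxygen, formylate next to it, cap the first oxygen, exchange the new formyl for oxygen) decides which oxygen ends up free.

20 back to 14 (through 18, 17 and 16): the same four operations on ring D. Here the oxygen introduced second (d6) is the free one and the first (d1) carries the allyl group, as required for joining ring E before ring C.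

4 to 1, 24 to 21, 28 to 27: functional-group changes only. These are benzylation and adjustment of the carboxyl oxidation level for ring A, benzylation and formylation between the two ether oxygens for ring E, and benzylation for ring C.

## Other disconnections considered

Alternative 1: The cut runs through ring D itself. The d1–d2 bond is opened and the ring is traced back to a squaric acid derivative that already carries the ring E aryloxy group.
- Forward key step: the cyclobutenone A2 would be heated. It is a 4-hydroxy-4-(1-methoxyethenyl)cyclobutenone with the tris(benzyloxy)phenoxy group on carbon 2 and a benzyloxy group on carbon 3. Four-electron ring opening would give a dienylketene, six-electron closure would join the ketene carbon to the vinyl terminus, and tautomerisation would give the hydroquinone A1. In A1, d1 and d4 carry free hydroxyls, d6 the ring E ether, d5 a benzyl ether and d3 a methyl ether.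
- In its favour: all five oxygens of ring D are placed without ambiguity in one pericyclic step. The d6–O–E bond comes from an addition–elimination on the squarate and needs no activated arene. The free d1 hydroxyl is the nucleophile needed for c5. On ring D this is better than the chosen plan, which spends four steps (10 to 13) on the same task.
- Against it here: it settles one ring and one ether bond only, so the other three ether bonds would still need an activating device such as the formyl groups. The d3 methyl ether would have to be cleaved at the end beside thirteen hydroxyls, or replaced by a less accessible 1-(benzyloxy)vinyl nucleophile. The d4 hydroxyl would have to be benzylated without touching d1. The organolithium would have to choose the squarate carbonyl next to the benzyloxy carbon.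
- Comparison: in mechanism the thermal rearrangement is as well founded as the Baeyer–Villiger reaction. In step count the DE unit would come out about equal, since the ring E phenol would still be 16 and the adjustments at d3 and d4 cost what the ring construction saves. In scope it is the weaker plan, because it answers the smallest part of the ether problem.

Alternative 2: Ring A is not attached as an arene at all. The a4–a5 bond (equivalent to a3–a4 by symmetry) is cut and ring A is unfolded into a 3,5-dioxohexanoate chain on the b1 oxygen.
- Forward key step: the triketide ester A4 would be treated with NaOMe. The carbanion at the aryloxy-bearing carbon 6 would attack the ester carbonyl (Claisen closure of a six-membered ring), and the resulting cyclohexanetrione would enolise to the phloroglucinol A3.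
- In its favour: it follows the polyketide logic of the natural series. It avoids the most hindered ether formation of the chosen route (step 8) and takes ring A out of the peracid step, where ring A is the least favourable site. On both points it is better than the chosen plan. Ring A is symmetrical, so the closure raises no positional question.
- Against it here: in a 3,5-dioxo ester the acidic positions are carbons 2 and 4, not carbon 6. Closure through oxygen to a hydroxypyranone or an aldol closure would compete with the required Claisen mode. The chain would have to be built on the b1 oxygen of a tetrameric phenol, the most valuable intermediate. The B–C, C–D and D–E ethers would still need the formyl tactic.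
- Comparison: step count is about equal (chain assembly against steps 1 to 3, 8 and 9). The alternative is better in avoiding a hindered coupling and worse in the certainty of its ring closure and in linearity.

Alternative 3: Both ether bonds of ring C (c1–O and c5–O) are cut at once and only ring C is kept as an aldehyde.
- Forward key step: 28 would take up the phenoxide of A6 at the fluoride para to formyl and then, in the same pot, the phenoxide of A7 at the ortho fluoride, to give the pentamer monoaldehyde A5. A single Baeyer–Villiger oxidation and hydrogenolysis of twelve benzyl ethers would follow.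
- In its favour: electrophile and mechanism are the same as in steps 19 and 20, so on ring C it is the equal of the chosen plan. It saves one isolation. The late oxidation concerns one aldehyde only, and that on the most favourable ring, which is better than a threefold reaction.
- Against it here: rings A and E no longer carry any activation. The A–B and D–E ethers inside A6 and A7 would have to be made between electron-rich, doubly ortho-substituted partners, the weakest case of copper coupling. Otherwise they would have to be made with formyl groups that are exchanged early: A6 would be reachable from 12 and A7 from 25, each by oxidation, benzylation and deallylation. That costs about four steps more than the one-pot saves. The one-pot order also requires the first phenoxide to be consumed completely before the second is added.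
- Comparison: the chosen plan is this idea extended to all three electron-poor rings. Alternative 3 is equal at ring C, safer at the oxidation stage, and longer or weaker in the fragments.

Key step: step 21

Remark on the chemistry: with the locants defined above, 30 and 32 agree atom for atom with the target, so no structure needed correction; the additions to the design are the allyl group as temporary protection of b6 and d1, copper catalysis for the hindered bromide of ring A, and the stepwise order para then ortho on ring C.

## Route

Step 1
Reactants: 1 4-bromo-3,5-dihydroxybenzoic acid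
Product: 2 benzyl 3,5-bis(benzyloxy)-4-bromobenzoate
Conditions: BnBr (3.3 equiv), K2CO3, DMF, 60 °C
Reagents that add atoms: benzyl bromide, BrCc1ccccc1
Why: Williamson-type O-alkylation (SN2) of both phenoxides and of the carboxylate; the aryl bromide is inert to carbonate.

Step 2
Reactants: 2 benzyl 3,5-bis(benzyloxy)-4-bromobenzoate
Product: 3 [3,5-bis(benzyloxy)-4-bromophenyl]methanol
Conditions: i-Bu2AlH (3 equiv), CH2Cl2, −78 to 0 °C
Reagents that add atoms: none
Why: Hydride reduction of the ester to the primary alcohol; aryl bromide and benzyl ethers are not touched at low temperature.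

Step 3
Reactants: 3 [3,5-bis(benzyloxy)-4-bromophenyl]methanol
Product: 4 3,5-bis(benzyloxy)-4-bromobenzaldehyde
Conditions: MnO2 (excess), CH2Cl2, rt
Reagents that add atoms: none
Why: MnO2 oxidation is selective for benzylic alcohols and stops at the aldehyde.

Step 4
Reactants: 5 2,4-bis(benzyloxy)benzaldehyde
Product: 7 2,4-bis(benzyloxy)phenol, via 2,4-bis(benzyloxy)phenyl formate 6 (not isolated)
Conditions: mCPBA (1.3 equiv), CH2Cl2, 0 °C to rt; aq. NaHCO3/Na2S2O3 wash; K2CO3 (cat.), MeOH, rt
Reagents that add atoms: m-chloroperoxybenzoic acid, OOC(=O)c1cccc(Cl)c1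
Why: Baeyer–Villiger (Dakin-type) oxidation: the ortho and para benzyloxy donors make aryl migration in the Criegee adduct much faster than hydride migration; the formate is then methanolysed. The new oxygen is the future b6 oxygen.

Step 5
Reactants: 7 2,4-bis(benzyloxy)phenol
Product: 8 3,5-bis(benzyloxy)-2-hydroxybenzaldehyde
Conditions: MgCl2 (2 equiv), Et3N (4 equiv), (CH2O)n (6 equiv), THF, reflux
Reagents that add atoms: formaldehyde (as paraformaldehyde), C=O
Why: Magnesium-mediated ortho-formylation of a phenol: the magnesium phenoxide delivers formaldehyde only to the single free ortho carbon (the future b1), and the hydroxymethyl magnesium alkoxide passes hydride to a second formaldehyde (Oppenauer-type) to give the salicylaldehyde.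

Step 6
Reactants: 8 3,5-bis(benzyloxy)-2-hydroxybenzaldehyde
Product: 9 2-(allyloxy)-3,5-bis(benzyloxy)benzaldehyde
Conditions: allyl bromide (1.5 equiv), K2CO3, DMF, 50 °C
Reagents that add atoms: allyl bromide, C=CCBr
Why: Williamson allylation of the chelated phenol; allyl is chosen because it is orthogonal to benzyl, inert to peracid at 0 °C, to phosphate and carbonate bases and to copper catalysis, and removable by zerovalent palladium.

Step 7
Reactants: 9 2-(allyloxy)-3,5-bis(benzyloxy)benzaldehyde
Product: 11 2-(allyloxy)-3,5-bis(benzyloxy)phenol, via 2-(allyloxy)-3,5-bis(benzyloxy)phenyl formate 10 (not isolated)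
Conditions: mCPBA (1.3 equiv), CH2Cl2, 0 °C to rt; aq. NaHCO3/Na2S2O3 wash; K2CO3 (cat.), MeOH, rt (argon)
Reagents that add atoms: m-chloroperoxybenzoic acid, OOC(=O)c1cccc(Cl)c1
Why: Baeyer–Villiger oxidation as for 2,3-dialkoxybenzaldehydes: the ortho allyloxy oxygen supports aryl migration, and the monosubstituted allyl alkene is epoxidised far more slowly than the electron-rich aldehyde reacts. The free hydroxyl of 11 is the b1 oxygen, the allyl ether the b6 oxygen.

Step 8
Reactants: 11 2-(allyloxy)-3,5-bis(benzyloxy)phenol; 4 3,5-bis(benzyloxy)-4-bromobenzaldehyde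
Product: 12 4-[2-(allyloxy)-3,5-bis(benzyloxy)phenoxy]-3,5-bis(benzyloxy)benzaldehyde
Conditions: CuI (10 mol %), picolinic acid (20 mol %), K3PO4 (2 equiv), DMSO, 90 °C, argon
Reagents that add atoms: none
Why: Ullmann-type copper-catalysed aryl ether synthesis: the phenoxide of 11 displaces the bromide of 4, whose C–Br bond is activated by the para formyl group. The picolinate ligand suits ortho-substituted partners, and the allyl ether, benzyl ethers and non-enolisable aldehyde are inert to K3PO4 in DMSO.

Step 9
Reactants: 12 4-[2-(allyloxy)-3,5-bis(benzyloxy)phenoxy]-3,5-bis(benzyloxy)benzaldehyde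
Product: 13 3,5-bis(benzyloxy)-4-[3,5-bis(benzyloxy)-2-hydroxyphenoxy]benzaldehyde
Conditions: Pd(PPh3)4 (5 mol %), morpholine (5 equiv), THF, rt
Reagents that add atoms: none
Why: Tsuji–Trost deallylation: zerovalent palladium ionises the aryl allyl ether to the phenoxide and a π-allyl complex that morpholine captures. Benzyl ethers and the aldehyde are untouched, since any aminal reverts on work-up.

Step 10
Reactants: 14 3,4,5-tris(benzyloxy)benzaldehyde
Product: 16 3,4,5-tris(benzyloxy)phenol, via 3,4,5-tris(benzyloxy)phenyl formate 15 (not isolated)
Conditions: mCPBA (1.5 equiv), CH2Cl2, 0 °C to rt; aq. NaHCO3/Na2S2O3 wash; K2CO3 (cat.), MeOH, rt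
Reagents that add atoms: m-chloroperoxybenzoic acid, OOC(=O)c1cccc(Cl)c1
Why: Baeyer–Villiger oxidation of a 3,4,5-trialkoxybenzaldehyde, in which the para alkoxy oxygen supports aryl migration. The new oxygen is the future d1 oxygen.

Step 11
Reactants: 16 3,4,5-tris(benzyloxy)phenol
Product: 17 2,3,4-tris(benzyloxy)-6-hydroxybenzaldehyde
Conditions: MgCl2 (2 equiv), Et3N (4 equiv), (CH2O)n (6 equiv), THF, reflux
Reagents that add atoms: formaldehyde (as paraformaldehyde), C=O
Why: Magnesium-mediated ortho-formylation; the two ortho positions are equivalent and the para position is blocked, so only one product can form. The formyl carbon marks the future d6.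

Step 12
Reactants: 17 2,3,4-tris(benzyloxy)-6-hydroxybenzaldehyde
Product: 18 6-(allyloxy)-2,3,4-tris(benzyloxy)benzaldehyde
Conditions: allyl bromide (1.5 equiv), K2CO3, DMF, 50 °C
Reagents that add atoms: allyl bromide, C=CCBr
Why: Williamson allylation of the salicylaldehyde hydroxyl, which caps the d1 oxygen.

Step 13
Reactants: 18 6-(allyloxy)-2,3,4-tris(benzyloxy)benzaldehyde
Product: 20 6-(allyloxy)-2,3,4-tris(benzyloxy)phenol, via 6-(allyloxy)-2,3,4-tris(benzyloxy)phenyl formate 19 (not isolated)
Conditions: mCPBA (1.3 equiv), CH2Cl2, 0 °C; aq. NaHCO3/Na2S2O3 wash; K2CO3 (cat.), MeOH, rt (argon)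
Reagents that add atoms: m-chloroperoxybenzoic acid, OOC(=O)c1cccc(Cl)c1
Why: Baeyer–Villiger oxidation of an aldehyde with two ortho and one para oxygen donors, the most favourable case; the allyl alkene is not expected to compete at 0 °C. The free hydroxyl of 20 is the d6 oxygen.

Step 14
Reactants: 21 5-fluororesorcinol
Product: 22 1,3-bis(benzyloxy)-5-fluorobenzene
Conditions: BnBr (2.2 equiv), K2CO3, DMF, 50 °C
Reagents that add atoms: benzyl bromide, BrCc1ccccc1
Why: Williamson O-benzylation of both phenols; the unactivated fluoride is inert.

Step 15
Reactants: 22 1,3-bis(benzyloxy)-5-fluorobenzene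
Product: 24 2,6-bis(benzyloxy)-4-fluorobenzaldehyde, via [2,6-bis(benzyloxy)-4-fluorophenyl]lithium 23 (not isolated)
Conditions: n-BuLi (1.1 equiv), THF, −78 to −30 °C; DMF, −78 °C to rt; aq. NH4Cl
Reagents that add atoms: N,N-dimethylformamide, CN(C)C=O
Why: Directed ortho-metalation: the two benzyloxy oxygens together guide n-BuLi to the carbon between them (para to fluorine), as in 1,3-dialkoxybenzenes. No amine additive is used, so coordination and not the acidity beside fluorine should decide the site, and the low temperature suppresses benzylic metalation; DMF then formylates the aryllithium.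

Step 16
Reactants: 20 6-(allyloxy)-2,3,4-tris(benzyloxy)phenol; 24 2,6-bis(benzyloxy)-4-fluorobenzaldehyde
Product: 25 4-[6-(allyloxy)-2,3,4-tris(benzyloxy)phenoxy]-2,6-bis(benzyloxy)benzaldehyde
Conditions: K2CO3 (2 equiv), DMF, 80 °C, argon
Reagents that add atoms: none
Why: Nucleophilic aromatic substitution (addition–elimination): the phenoxide adds para to the formyl group, which stabilises the Meisenheimer adduct, and fluoride leaves. The two benzyloxy groups are meta to the reacting carbon and do not deactivate it by resonance.

Step 17
Reactants: 25 4-[6-(allyloxy)-2,3,4-tris(benzyloxy)phenoxy]-2,6-bis(benzyloxy)benzaldehyde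
Product: 26 2,6-bis(benzyloxy)-4-[2,3,4-tris(benzyloxy)-6-hydroxyphenoxy]benzaldehyde
Conditions: Pd(PPh3)4 (5 mol %), morpholine (5 equiv), THF, rt
Reagents that add atoms: none
Why: Tsuji–Trost deallylation with zerovalent palladium, as in step 9; it frees the d1 hydroxyl and leaves aldehyde, benzyl ethers and the diaryl ether alone.

Step 18
Reactants: 27 2,4-difluoro-6-hydroxybenzaldehyde
Product: 28 2-(benzyloxy)-4,6-difluorobenzaldehyde
Conditions: BnBr (1.1 equiv), K2CO3, DMF, rt
Reagents that add atoms: benzyl bromide, BrCc1ccccc1
Why: Williamson O-benzylation at room temperature; the weakly nucleophilic, chelated phenoxide is alkylated faster than it can displace a fluoride of a second molecule.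

Step 19
Reactants: 13 3,5-bis(benzyloxy)-4-[3,5-bis(benzyloxy)-2-hydroxyphenoxy]benzaldehyde; 28 2-(benzyloxy)-4,6-difluorobenzaldehyde
Product: 29 3,5-bis(benzyloxy)-4-{3,5-bis(benzyloxy)-2-[3-(benzyloxy)-5-fluoro-4-formylphenoxy]phenoxy}benzaldehyde
Conditions: K2CO3 (2 equiv), 28 (1.3 equiv), DMF, rt to 50 °C
Reagents that add atoms: none
Why: Nucleophilic aromatic substitution through a formyl-stabilised Meisenheimer adduct. The bulky, doubly ortho-substituted phenoxide of 13 should choose the open fluoride para to formyl (c1) over the one beside the formyl group, the more so in a polar aprotic solvent where chelation-guided ortho attack is weak. The small excess of 28 and the new aryloxy donor in the product guard against double substitution.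

Step 20
Reactants: 29 3,5-bis(benzyloxy)-4-{3,5-bis(benzyloxy)-2-[3-(benzyloxy)-5-fluoro-4-formylphenoxy]phenoxy}benzaldehyde; 26 2,6-bis(benzyloxy)-4-[2,3,4-tris(benzyloxy)-6-hydroxyphenoxy]benzaldehyde
Product: 30 pentamer trialdehyde (formyl on a1, c4 and e4; ten benzyl ethers)
Conditions: Cs2CO3 (2 equiv), DMSO, 80 °C, argon
Reagents that add atoms: none
Why: Second nucleophilic aromatic substitution, now at the fluoride ortho to the ring C formyl group (c5); the phenoxide of 26 is hindered on one side only and Cs2CO3 in DMSO gives a loosely paired phenoxide. Fluoride is a far better leaving group than the aryloxides para to formyl groups, so exchange of the existing ethers is not expected at this temperature.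

Step 21
Reactants: 30 pentamer trialdehyde
Product: 32 pentamer triphenol, via pentamer triformate 31 (not isolated)
Conditions: mCPBA (4.5 equiv), CH2Cl2, 0 °C to rt; aq. NaHCO3/Na2S2O3 wash; crude 31, K2CO3 (cat.), MeOH/THF, rt, argon
Reagents that add atoms: m-chloroperoxybenzoic acid, OOC(=O)c1cccc(Cl)c1
Why: The peracid adds to each of the three formyl groups to give Criegee adducts, and in each the aryl group migrates to oxygen with loss of m-chlorobenzoate, giving the triformate 31; carbonate-catalysed methanolysis then frees the three phenols. The closest known reaction type is the Baeyer–Villiger (Dakin-type) oxidation of alkoxy- and aryloxybenzaldehydes to aryl formates, the reaction already used in steps 4, 7, 10 and 13. No ring is closed and no stereocentre is formed; three C–C bonds are exchanged for three C–O bonds at a1, c4 and e4. The selectivity needed is aryl over hydride migration at every site. On rings C and E it is secured by two ortho oxygens and a para aryloxy oxygen, on ring A by the para aryloxy oxygen alone, so ring A is the slowest site and sets time and excess of peracid. Positional selectivity is not needed, because oxygen enters exactly where each formyl carbon was attached. The electron-rich rings are protected by the order of events: the aryl formates are much less oxidisable than phenols, and the peracid is destroyed before methanolysis, so the free phenols never meet the oxidant.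

Step 22
Reactants: 32 pentamer triphenol
Product: 33 pseudopentafuhalol D
Conditions: H2 (1 atm), 10% Pd/C, THF/MeOH, rt; filtration and concentration under argon
Reagents that add atoms: none
Why: Hydrogenolysis of the ten benzyl ethers over palladium on carbon; diaryl ethers and the arene rings are stable at one atmosphere, and the neutral medium avoids base-promoted air oxidation of the polyphenol.

## Compound list

1 | 4-bromo-3,5-dihydroxybenzoic acid | OC(=O)c1cc(O)c(Br)c(O)c1 | starting material
2 | benzyl 3,5-bis(benzyloxy)-4-bromobenzoate | O=C(OCc1ccccc1)c1cc(OCc2ccccc2)c(Br)c(OCc2ccccc2)c1 | intermediate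
3 | [3,5-bis(benzyloxy)-4-bromophenyl]methanol | OCc1cc(OCc2ccccc2)c(Br)c(OCc2ccccc2)c1 | intermediate
4 | 3,5-bis(benzyloxy)-4-bromobenzaldehyde | O=Cc1cc(OCc2ccccc2)c(Br)c(OCc2ccccc2)c1 | intermediate
5 | 2,4-bis(benzyloxy)benzaldehyde | O=Cc1ccc(OCc2ccccc2)cc1OCc1ccccc1 | starting material
6 | 2,4-bis(benzyloxy)phenyl formate | O=COc1ccc(OCc2ccccc2)cc1OCc1ccccc1 | intermediate (not isolated)
7 | 2,4-bis(benzyloxy)phenol | Oc1ccc(OCc2ccccc2)cc1OCc1ccccc1 | intermediate
8 | 3,5-bis(benzyloxy)-2-hydroxybenzaldehyde | O=Cc1cc(OCc2ccccc2)cc(OCc2ccccc2)c1O | intermediate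
9 | 2-(allyloxy)-3,5-bis(benzyloxy)benzaldehyde | O=Cc1cc(OCc2ccccc2)cc(OCc2ccccc2)c1OCC=C | intermediate
10 | 2-(allyloxy)-3,5-bis(benzyloxy)phenyl formate | O=COc1cc(OCc2ccccc2)cc(OCc2ccccc2)c1OCC=C | intermediate (not isolated)
11 | 2-(allyloxy)-3,5-bis(benzyloxy)phenol | Oc1cc(OCc2ccccc2)cc(OCc2ccccc2)c1OCC=C | intermediate
12 | 4-[2-(allyloxy)-3,5-bis(benzyloxy)phenoxy]-3,5-bis(benzyloxy)benzaldehyde | O=Cc1cc(OCc2ccccc2)c(Oc2cc(OCc3ccccc3)cc(OCc3ccccc3)c2OCC=C)c(OCc2ccccc2)c1 | intermediate
13 | 3,5-bis(benzyloxy)-4-[3,5-bis(benzyloxy)-2-hydroxyphenoxy]benzaldehyde | O=Cc1cc(OCc2ccccc2)c(Oc2cc(OCc3ccccc3)cc(OCc3ccccc3)c2O)c(OCc2ccccc2)c1 | intermediate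
14 | 3,4,5-tris(benzyloxy)benzaldehyde | O=Cc1cc(OCc2ccccc2)c(OCc2ccccc2)c(OCc2ccccc2)c1 | starting material
15 | 3,4,5-tris(benzyloxy)phenyl formate | O=COc1cc(OCc2ccccc2)c(OCc2ccccc2)c(OCc2ccccc2)c1 | intermediate (not isolated)
16 | 3,4,5-tris(benzyloxy)phenol | Oc1cc(OCc2ccccc2)c(OCc2ccccc2)c(OCc2ccccc2)c1 | intermediate
17 | 2,3,4-tris(benzyloxy)-6-hydroxybenzaldehyde | O=Cc1c(O)cc(OCc2ccccc2)c(OCc2ccccc2)c1OCc1ccccc1 | intermediate
18 | 6-(allyloxy)-2,3,4-tris(benzyloxy)benzaldehyde | O=Cc1c(OCC=C)cc(OCc2ccccc2)c(OCc2ccccc2)c1OCc1ccccc1 | intermediate
19 | 6-(allyloxy)-2,3,4-tris(benzyloxy)phenyl formate | O=COc1c(OCC=C)cc(OCc2ccccc2)c(OCc2ccccc2)c1OCc1ccccc1 | intermediate (not isolated)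
20 | 6-(allyloxy)-2,3,4-tris(benzyloxy)phenol | Oc1c(OCC=C)cc(OCc2ccccc2)c(OCc2ccccc2)c1OCc1ccccc1 | intermediate
21 | 5-fluororesorcinol (5-fluorobenzene-1,3-diol) | Oc1cc(O)cc(F)c1 | starting material
22 | 1,3-bis(benzyloxy)-5-fluorobenzene | Fc1cc(OCc2ccccc2)cc(OCc2ccccc2)c1 | intermediate
23 | [2,6-bis(benzyloxy)-4-fluorophenyl]lithium | [Li]c1c(OCc2ccccc2)cc(F)cc1OCc1ccccc1 | intermediate (not isolated)
24 | 2,6-bis(benzyloxy)-4-fluorobenzaldehyde | O=Cc1c(OCc2ccccc2)cc(F)cc1OCc1ccccc1 | intermediate
25 | 4-[6-(allyloxy)-2,3,4-tris(benzyloxy)phenoxy]-2,6-bis(benzyloxy)benzaldehyde | O=Cc1c(OCc2ccccc2)cc(Oc2c(OCC=C)cc(OCc3ccccc3)c(OCc3ccccc3)c2OCc2ccccc2)cc1OCc1ccccc1 | intermediate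
26 | 2,6-bis(benzyloxy)-4-[2,3,4-tris(benzyloxy)-6-hydroxyphenoxy]benzaldehyde | O=Cc1c(OCc2ccccc2)cc(Oc2c(O)cc(OCc3ccccc3)c(OCc3ccccc3)c2OCc2ccccc2)cc1OCc1ccccc1 | intermediate
27 | 2,4-difluoro-6-hydroxybenzaldehyde | O=Cc1c(O)cc(F)cc1F | starting material
28 | 2-(benzyloxy)-4,6-difluorobenzaldehyde | O=Cc1c(OCc2ccccc2)cc(F)cc1F | intermediate
29 | 3,5-bis(benzyloxy)-4-{3,5-bis(benzyloxy)-2-[3-(benzyloxy)-5-fluoro-4-formylphenoxy]phenoxy}benzaldehyde | O=Cc1cc(OCc2ccccc2)c(Oc2cc(OCc3ccccc3)cc(OCc3ccccc3)c2Oc2cc(OCc3ccccc3)c(C=O)c(F)c2)c(OCc2ccccc2)c1 | intermediate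
30 | pentamer trialdehyde (formyl on a1, c4 and e4; benzyl ethers on a3, a5, b3, b5, c3, d3, d4, d5, e3, e5) | O=Cc1cc(OCc2ccccc2)c(Oc2cc(OCc3ccccc3)cc(OCc3ccccc3)c2Oc2cc(OCc3ccccc3)c(C=O)c(Oc3cc(OCc4ccccc4)c(OCc4ccccc4)c(OCc4ccccc4)c3Oc3cc(OCc4ccccc4)c(C=O)c(OCc4ccccc4)c3)c2)c(OCc2ccccc2)c1 | intermediate
31 | pentamer triformate (formyloxy on a1, c4 and e4; ten benzyl ethers) | O=COc1cc(OCc2ccccc2)c(Oc2cc(OCc3ccccc3)cc(OCc3ccccc3)c2Oc2cc(OCc3ccccc3)c(OC=O)c(Oc3cc(OCc4ccccc4)c(OCc4ccccc4)c(OCc4ccccc4)c3Oc3cc(OCc4ccccc4)c(OC=O)c(OCc4ccccc4)c3)c2)c(OCc2ccccc2)c1 | intermediate (not isolated)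
32 | pentamer triphenol (hydroxyl on a1, c4 and e4; ten benzyl ethers) | Oc1cc(OCc2ccccc2)c(Oc2cc(OCc3ccccc3)cc(OCc3ccccc3)c2Oc2cc(OCc3ccccc3)c(O)c(Oc3cc(OCc4ccccc4)c(OCc4ccccc4)c(OCc4ccccc4)c3Oc3cc(OCc4ccccc4)c(O)c(OCc4ccccc4)c3)c2)c(OCc2ccccc2)c1 | intermediate
33 | pseudopentafuhalol D | Oc1cc(O)c(Oc2cc(O)cc(O)c2Oc2cc(O)c(O)c(Oc3cc(O)c(O)c(O)c3Oc3cc(O)c(O)c(O)c3)c2)c(O)c1 | target

## Step count and least certain steps

Total step count: 22. Longest linear sequence: 10 steps (steps 4, 5, 6, 7, 8, 9, 19, 20, 21 and 22, from 5 to 33).

**Step 21 (key step).** The most likely failure is incomplete aryl migration at ring A. There the only donor ortho or para to the formyl group is the a4 aryloxy oxygen, which its two benzyloxy neighbours twist out of conjugation. Hydride migration to the benzoic acid may then compete, and forcing the reaction invites peracid attack on the very electron-rich rings B and D. The fallback sets out from 30 and returns at 32. It replaces the competing migrating group, hydride, by methyl, which migrates far less readily than an electron-rich aryl group. MeMgBr in THF at 0 °C would give the tris(1-hydroxyethyl) pentamer F1 as a mixture of diastereomers. MnO2 would oxidise it to the tris-acetyl pentamer F2. Baeyer–Villiger oxidation of the three aryl methyl ketones with mCPBA would give the pentamer triacetate F3, which K2CO3 in MeOH would cleave to 32.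

**Step 8.** The most likely failure is slow activation of the C–Br bond between two benzyloxy groups. The aldehyde would then sit for a long time in hot basic DMSO, and base-induced disproportionation of the aldehyde and reduction of C–Br to C–H could overtake the coupling. The fallback sets out from 2 and 11 and returns at 12. The copper-catalysed coupling would be run at the ester oxidation level, where higher temperatures can be used, to give benzyl 4-[2-(allyloxy)-3,5-bis(benzyloxy)phenoxy]-3,5-bis(benzyloxy)benzoate F4. Reduction with i-Bu2AlH would give {4-[2-(allyloxy)-3,5-bis(benzyloxy)phenoxy]-3,5-bis(benzyloxy)phenyl}methanol F5, and MnO2 would then give 12.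

**Step 15.** The most likely failure is metalation at the wrong site. Deprotonation beside fluorine would be followed by loss of LiF to an aryne, and deprotonation at a benzylic CH2 by Wittig rearrangement. Both are possible because fluorine acidifies its neighbours and benzyl ethers are themselves metalated by alkyllithiums. The fallback sets out from 20 and returns at 25; it avoids organolithium chemistry and replaces steps 14 to 16. Purchased 4-bromo-2,6-difluorobenzaldehyde F6 would be treated with BnOH and NaH in THF. Both fluorides ortho to the formyl group would be displaced, giving 2,6-bis(benzyloxy)-4-bromobenzaldehyde F7. Copper-catalysed coupling of F7 with 20 (CuI, picolinic acid, K3PO4, DMSO, 90 °C) at the unhindered bromide para to formyl would give 25.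

**Step 20.** The most likely failure is a sluggish addition to the fluoride beside the formyl group. The ring is by then deactivated by the para aryloxy group and the nucleophile is a large phenoxide. Long heating would open the way to exchange of the aryloxy groups para to formyl groups and so to scrambled fragments. The fallback sets out from 26 and 13 and returns at 30; it reverses the order at ring C and also removes the para/ortho question of step 19. Purchased 4-bromo-2-fluoro-6-hydroxybenzaldehyde F8 would be benzylated (BnBr, K2CO3) to 2-(benzyloxy)-4-bromo-6-fluorobenzaldehyde F9. The phenoxide of 26 would displace its only fluoride (K2CO3, DMF, 60 °C) on a ring not yet deactivated, giving the CDE bromide F10. Copper-catalysed coupling of F10 with 13 (CuI, picolinic acid, K3PO4, DMSO, 90 °C) at the unhindered bromide would give 30.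

**Step 22.** The most likely failure is incomplete hydrogenolysis, because partly debenzylated intermediates lose solubility and coat the catalyst. Air oxidation of the polyphenol on the catalyst during filtration is a second risk. The fallback sets out from 32 and returns at 33. BCl3 with pentamethylbenzene as benzyl cation scavenger in CH2Cl2 at −78 °C would cleave all ten benzyl ethers in homogeneous solution without hydrogen or metal. It makes no new compound (entry F0).

## Further compounds

F1 | step 21 | tris(1-hydroxyethyl) pentamer (CH(OH)CH3 in place of each formyl group of 30; mixture of diastereomers) | CC(O)c1cc(OCc2ccccc2)c(Oc2cc(OCc3ccccc3)cc(OCc3ccccc3)c2Oc2cc(OCc3ccccc3)c(C(C)O)c(Oc3cc(OCc4ccccc4)c(OCc4ccccc4)c(OCc4ccccc4)c3Oc3cc(OCc4ccccc4)c(C(C)O)c(OCc4ccccc4)c3)c2)c(OCc2ccccc2)c1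
F2 | step 21 | tris-acetyl pentamer (acetyl in place of each formyl group of 30) | CC(=O)c1cc(OCc2ccccc2)c(Oc2cc(OCc3ccccc3)cc(OCc3ccccc3)c2Oc2cc(OCc3ccccc3)c(C(C)=O)c(Oc3cc(OCc4ccccc4)c(OCc4ccccc4)c(OCc4ccccc4)c3Oc3cc(OCc4ccccc4)c(C(C)=O)c(OCc4ccccc4)c3)c2)c(OCc2ccccc2)c1
F3 | step 21 | pentamer triacetate (acetoxy on a1, c4 and e4; ten benzyl ethers) | CC(=O)Oc1cc(OCc2ccccc2)c(Oc2cc(OCc3ccccc3)cc(OCc3ccccc3)c2Oc2cc(OCc3ccccc3)c(OC(C)=O)c(Oc3cc(OCc4ccccc4)c(OCc4ccccc4)c(OCc4ccccc4)c3Oc3cc(OCc4ccccc4)c(OC(C)=O)c(OCc4ccccc4)c3)c2)c(OCc2ccccc2)c1
F4 | step 8 | benzyl 4-[2-(allyloxy)-3,5-bis(benzyloxy)phenoxy]-3,5-bis(benzyloxy)benzoate | O=C(OCc1ccccc1)c1cc(OCc2ccccc2)c(Oc2cc(OCc3ccccc3)cc(OCc3ccccc3)c2OCC=C)c(OCc2ccccc2)c1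
F5 | step 8 | {4-[2-(allyloxy)-3,5-bis(benzyloxy)phenoxy]-3,5-bis(benzyloxy)phenyl}methanol | OCc1cc(OCc2ccccc2)c(Oc2cc(OCc3ccccc3)cc(OCc3ccccc3)c2OCC=C)c(OCc2ccccc2)c1
F6 | step 15 | 4-bromo-2,6-difluorobenzaldehyde | O=Cc1c(F)cc(Br)cc1F
F7 | step 15 | 2,6-bis(benzyloxy)-4-bromobenzaldehyde | O=Cc1c(OCc2ccccc2)cc(Br)cc1OCc1ccccc1
F8 | step 20 | 4-bromo-2-fluoro-6-hydroxybenzaldehyde | O=Cc1c(O)cc(Br)cc1F
F9 | step 20 | 2-(benzyloxy)-4-bromo-6-fluorobenzaldehyde | O=Cc1c(OCc2ccccc2)cc(Br)cc1F
F10 | step 20 | CDE bromide: 2-(benzyloxy)-4-bromo-6-{3,4,5-tris(benzyloxy)-2-[3,5-bis(benzyloxy)-4-formylphenoxy]phenoxy}benzaldehyde | O=Cc1c(OCc2ccccc2)cc(Br)cc1Oc1cc(OCc2ccccc2)c(OCc2ccccc2)c(OCc2ccccc2)c1Oc1cc(OCc2ccccc2)c(C=O)c(OCc2ccccc2)c1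
F0 | step 22 | none | none
A1 | alternative 1 | DE hydroquinone: 3-(benzyloxy)-5-methoxy-2-[3,4,5-tris(benzyloxy)phenoxy]benzene-1,4-diol | Oc1cc(OC)c(O)c(OCc2ccccc2)c1Oc1cc(OCc2ccccc2)c(OCc2ccccc2)c(OCc2ccccc2)c1
A2 | alternative 1 | racemic 3-(benzyloxy)-4-hydroxy-4-(1-methoxyethenyl)-2-[3,4,5-tris(benzyloxy)phenoxy]cyclobut-2-en-1-one | O=C1C(Oc2cc(OCc3ccccc3)c(OCc3ccccc3)c(OCc3ccccc3)c2)=C(OCc2ccccc2)C1(O)C(OC)=C
A3 | alternative 2 | decabenzyl pentamer with free ring A triol | Oc1cc(O)c(Oc2cc(OCc3ccccc3)cc(OCc3ccccc3)c2Oc2cc(OCc3ccccc3)c(OCc3ccccc3)c(Oc3cc(OCc4ccccc4)c(OCc4ccccc4)c(OCc4ccccc4)c3Oc3cc(OCc4ccccc4)c(OCc4ccccc4)c(OCc4ccccc4)c3)c2)c(O)c1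
A4 | alternative 2 | triketide ester: methyl 3,5-dioxo-6-aryloxyhexanoate on the b1 oxygen of the decabenzyl BCDE unit | COC(=O)CC(=O)CC(=O)COc1cc(OCc2ccccc2)cc(OCc2ccccc2)c1Oc1cc(OCc2ccccc2)c(OCc2ccccc2)c(Oc2cc(OCc3ccccc3)c(OCc3ccccc3)c(OCc3ccccc3)c2Oc2cc(OCc3ccccc3)c(OCc3ccccc3)c(OCc3ccccc3)c2)c1
A5 | alternative 3 | pentamer monoaldehyde (formyl on c4; twelve benzyl ethers) | O=Cc1c(Oc2cc(OCc3ccccc3)c(OCc3ccccc3)c(OCc3ccccc3)c2Oc2cc(OCc3ccccc3)c(OCc3ccccc3)c(OCc3ccccc3)c2)cc(Oc2c(OCc3ccccc3)cc(OCc3ccccc3)cc2Oc2c(OCc3ccccc3)cc(OCc3ccccc3)cc2OCc2ccccc2)cc1OCc1ccccc1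
A6 | alternative 3 | 2,4-bis(benzyloxy)-6-[2,4,6-tris(benzyloxy)phenoxy]phenol | Oc1c(OCc2ccccc2)cc(OCc2ccccc2)cc1Oc1c(OCc2ccccc2)cc(OCc2ccccc2)cc1OCc1ccccc1
A7 | alternative 3 | 3,4,5-tris(benzyloxy)-2-[3,4,5-tris(benzyloxy)phenoxy]phenol | Oc1cc(OCc2ccccc2)c(OCc2ccccc2)c(OCc2ccccc2)c1Oc1cc(OCc2ccccc2)c(OCc2ccccc2)c(OCc2ccccc2)c1
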